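The runs stem from a simulated flask for substances that don't exist; noise was put on by code.

**The ceiling.** E in the flask could not stand above what L had sent down its own branch, since the steps proposed let G take part of the lost L and let D come from E. So I reckoned with a branching share, the selectivity of L between the two routes, and asked how [X] divided that share between E and D.

| setting | maple | flask |
|---|---|---|
| L | 0.10 M | 0.10 M |
| X | 1.5 mM | 1.0 mM |
| remark | run made earlier |  |
| time |  | 8.0 d |

maple run (percent of the L charged)

| time / h | E / % | D / % | L / % |
|---|---|---|---|
| 3.00 | 6.0 | 1.9 | 93.2 |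
| 5.00 | 6.7 | 1.9 | 89.6 |
| 8.00 | 10.7 | 1.5 | 84.0 |
| 15.0 | 17.5 | 3.3 | 73.5 |
| 25.0 | 21.5 | 4.5 | 59.6 |
| 40.0 | 29.8 | 12.5 | 41.5 |

(readings scatter by 1 percentage point)

- steps that have been proposed: L -> E; 2 X -> Q; X + E -> X + D; L -> G
- no earlier run changes the charge of X; that part of a forecast is a guess

- when, up to 8.0 d, the flask holds most E
- the amount of E, in percent of the L charged, at that time
- the first time at which E reaches 12%, in the same percent, in d

**What mattered.** The L constant hardly touched the ceiling: first-order loss from 41.5% left at 40.0 h gave 1.47% in the flask at 8.0 d, hardly any. It did scale the early times. [X] entered the split of the pool between E and D, not its size, though carrying the maple L loss over to 1.0 mM was a guess. The E and D readings counted directly: one standard deviation on either single reading moved the share by 1.7 percentage points.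

**My reckoning.** The last maple reading gave 72.3% as the branching share, E + D over the L lost. With 0.528 d⁻¹ for L and no E counted as lost to D, I estimated that E reached 12% at 0.344 d.

**The forecast.** It put the peak at 3 d (2.3 d to 4.8 d) with 38% (32% to 47%), and 12% at 0.37 d, later than my estimate: “Any loss of X through 2X→Q would make the peak later and higher, so I shade upward.”

**The flask.** It peaked at 3.94 d with 38.4% of E, and reached 12% at 0.402 d.

    L → E (k = 0.0150 h⁻¹)
    2 X → Q (k = 16.0 M⁻¹ h⁻¹)
    X + E → X + D (k = 21.0 M⁻¹ h⁻¹)
    L → G (k = 0.00630 h⁻¹)

At that peak it held 13.3% of L and 22.6% of D, so the share allowed 62.7% against 61.0% found as E + D. The neighbour with 2.5 × 10⁻⁴ M of X had 1.67% of L left at 8.00 d, which allowed 71.1%, and it held 45.5% of E and 23.7% of D, together 69.2%.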